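**Strategy**

The route rests on the disconnection of the aryl–allyl bond between C6 of ring A and C1'' of the geranyl chain. C6 lies between the C5 and C7 oxygens, and the C5 hydroxyl, chelated to the C4 carbonyl, is the only free phenol of a 7-O-protected chromone: it steers iodination to C6, and the two flanking MOM acetals later assist zinc insertion into that C–I bond. The key step converts the complete (2S)-6-iodoflavanone tris-MOM ether into its arylzinc iodide and couples it, under base-free Pd catalysis, with geranyl bromide, so that the 2E alkene and the C2 stereocentre are both carried through unchanged. C2 is set earlier by Rh-catalysed asymmetric conjugate arylation.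

Key step: step 6

Assumption: compounds 1, 5 and 8 are taken as catalogue compounds; the (S)-ligand in step 5 is assigned by analogy with the (S)-BINAP/2-cyclohexenone model (aryl to the Re face of C2) and would be exchanged for its antipode if a first assay pointed to 2R.

**Route**

Step 1
Reactants: 1 5,7-dihydroxy-4H-chromen-4-one
Product: 2 5-hydroxy-7-(methoxymethoxy)-4H-chromen-4-one
Conditions: MOMCl (1.1 equiv), K2CO3, acetone, 0 °C to rt
Reagents that add atoms: methoxymethyl chloride, COCCl
Why: Williamson etherification should stop at the more acidic, non-chelated 7-OH, because the 5-OH is held in a hydrogen bond to the C4 carbonyl.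

Step 2
Reactants: 2 5-hydroxy-7-(methoxymethoxy)-4H-chromen-4-one
Product: 3 5-hydroxy-6-iodo-7-(methoxymethoxy)-4H-chromen-4-one
Conditions: NIS (1.0 equiv), DMF, rt, dark
Reagents that add atoms: N-iodosuccinimide, O=C1CCC(=O)N1I
Why: Electrophilic aromatic iodination of 5-hydroxy-7-alkoxychromones is directed by the free chelated phenol to its only open ortho position, C6, while C8 and the electron-poor C3 should stay untouched under neutral conditions.

Step 3
Reactants: 3 5-hydroxy-6-iodo-7-(methoxymethoxy)-4H-chromen-4-one
Product: 4 6-iodo-5,7-bis(methoxymethoxy)-4H-chromen-4-one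
Conditions: NaH, then MOMCl, DMF, 0 °C to rt
Reagents that add atoms: methoxymethyl chloride, COCCl
Why: Irreversible deprotonation breaks the chelate and the phenoxide should be alkylated (Williamson ether synthesis) despite the flanking iodine, which removes the acidic proton that would quench the later arylzinc.

Step 4
Reactants: 5 2,6-dimethoxy-4-(4,4,5,5-tetramethyl-1,3,2-dioxaborolan-2-yl)phenol
Product: 6 2-[3,5-dimethoxy-4-(methoxymethoxy)phenyl]-4,4,5,5-tetramethyl-1,3,2-dioxaborolane
Conditions: MOMCl, K2CO3, acetone, reflux
Reagents that add atoms: methoxymethyl chloride, COCCl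
Why: Williamson etherification of the hindered phenol leaves the pinacol boronate intact and masks the ring-B hydroxyl against protonolysis of the arylzinc in step 6.

Step 5
Reactants: 4 6-iodo-5,7-bis(methoxymethoxy)-4H-chromen-4-one; 6 2-[3,5-dimethoxy-4-(methoxymethoxy)phenyl]-4,4,5,5-tetramethyl-1,3,2-dioxaborolane
Product: 7 (2S)-2-[3,5-dimethoxy-4-(methoxymethoxy)phenyl]-6-iodo-5,7-bis(methoxymethoxy)-2,3-dihydro-4H-chromen-4-one
Conditions: [RhCl(C2H4)2]2 (2.5 mol %), (S)-MeO-F12-BIPHEP (5.5 mol %), aq. KOH (0.2 equiv), toluene/H2O, 30 °C; 6 (2 equiv)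
Reagents that add atoms: none
Why: Rh(I)-catalysed asymmetric 1,4-addition of the arylboron reagent to the chromone enone (Hayashi–Miyaura reaction) should set C2, the electron-poor C2-symmetric bisphosphine (S)-2,2'-bis[bis(3,4,5-trifluorophenyl)phosphino]-6,6'-dimethoxybiphenyl being expected to deliver the aryl group to the Re face of C2 and so give 2S, while the hindered, electron-rich C–I bond should be inert to Rh(I).

Step 6
Reactants: 7 (2S)-2-[3,5-dimethoxy-4-(methoxymethoxy)phenyl]-6-iodo-5,7-bis(methoxymethoxy)-2,3-dihydro-4H-chromen-4-one; 8 geranyl bromide, (2E)-1-bromo-3,7-dimethylocta-2,6-diene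
Product: 10 (2S)-2-[3,5-dimethoxy-4-(methoxymethoxy)phenyl]-6-[(2E)-3,7-dimethylocta-2,6-dien-1-yl]-5,7-bis(methoxymethoxy)-2,3-dihydro-4H-chromen-4-one, via arylzinc iodide 9 (not isolated)
Conditions: Zn dust (activated with BrCH2CH2Br, TMSCl), LiCl, THF, 25–50 °C; filter from excess Zn; then 8 (1.3 equiv), Pd(PPh3)4 (5 mol %), THF, 0 °C to rt
Reagents that add atoms: none
Why: LiCl-mediated oxidative insertion of zinc into the C6–I bond, assisted by the two ortho acetal oxygens, should give arylzinc iodide 9, which tolerates the C4 ketone; Pd(0) then ionises geranyl bromide to the syn (π-geranyl)palladium bromide, the aryl group is transferred from zinc, and reductive elimination forms the C6–C1'' bond. The closest known reaction type is the Pd-catalysed Negishi coupling of arylzinc halides with geranyl and neryl halides. No ring is closed and no stereocentre is created; C2 should be untouched because the medium holds no base that could open ring C by a retro-oxa-Michael reaction. Three selectivities are needed: the site on ring A is fixed by the iodine at C6 between the C5 and C7 oxygens; bond formation at the CH2 terminus and not at the tertiary C3'' follows from reductive elimination at the less hindered end of the allyl ligand; and the 2''E geometry should be kept because the geranyl unit enters as the electrophile, so the π-allyl complex forms with retention and syn/anti exchange would need an η1 bond at the tertiary carbon. Excess zinc is removed before the bromide is added so that no geranylzinc species can form.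

Step 7
Reactants: 10 (2S)-2-[3,5-dimethoxy-4-(methoxymethoxy)phenyl]-6-[(2E)-3,7-dimethylocta-2,6-dien-1-yl]-5,7-bis(methoxymethoxy)-2,3-dihydro-4H-chromen-4-one
Product: 11 (2S)-6-[(2E)-3,7-dimethylocta-2,6-dien-1-yl]-5,7-dihydroxy-2-(4-hydroxy-3,5-dimethoxyphenyl)-2,3-dihydro-4H-chromen-4-one
Conditions: 3 M aq. HCl, MeOH, 40 °C
Reagents that add atoms: none
Why: Acid-catalysed acetal methanolysis should remove the three MOM groups as dimethoxymethane, and short exposure at moderate temperature should spare both trisubstituted alkenes and the C2 configuration.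

**Compound list**

1 | 5,7-dihydroxy-4H-chromen-4-one | O=c1ccoc2cc(O)cc(O)c12 | starting material
2 | 5-hydroxy-7-(methoxymethoxy)-4H-chromen-4-one | COCOc1cc(O)c2c(=O)ccoc2c1 | intermediate
3 | 5-hydroxy-6-iodo-7-(methoxymethoxy)-4H-chromen-4-one | COCOc1cc2occc(=O)c2c(O)c1I | intermediate
4 | 6-iodo-5,7-bis(methoxymethoxy)-4H-chromen-4-one | COCOc1cc2occc(=O)c2c(OCOC)c1I | intermediate
5 | 2,6-dimethoxy-4-(4,4,5,5-tetramethyl-1,3,2-dioxaborolan-2-yl)phenol | COc1cc(B2OC(C)(C)C(C)(C)O2)cc(OC)c1O | starting material
6 | 2-[3,5-dimethoxy-4-(methoxymethoxy)phenyl]-4,4,5,5-tetramethyl-1,3,2-dioxaborolane | COCOc1c(OC)cc(B2OC(C)(C)C(C)(C)O2)cc1OC | intermediate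
7 | (2S)-2-[3,5-dimethoxy-4-(methoxymethoxy)phenyl]-6-iodo-5,7-bis(methoxymethoxy)-2,3-dihydro-4H-chromen-4-one | COc1cc([C@@H]2CC(=O)c3c(cc(OCOC)c(I)c3OCOC)O2)cc(OC)c1OCOC | intermediate
8 | geranyl bromide, (2E)-1-bromo-3,7-dimethylocta-2,6-diene | BrC/C=C(\C)CCC=C(C)C | starting material
9 | {(2S)-2-[3,5-dimethoxy-4-(methoxymethoxy)phenyl]-5,7-bis(methoxymethoxy)-4-oxo-3,4-dihydro-2H-chromen-6-yl}zinc iodide (LiCl complex in THF, not isolated) | COc1cc([C@@H]2CC(=O)c3c(cc(OCOC)c([Zn]I)c3OCOC)O2)cc(OC)c1OCOC | intermediate
10 | (2S)-2-[3,5-dimethoxy-4-(methoxymethoxy)phenyl]-6-[(2E)-3,7-dimethylocta-2,6-dien-1-yl]-5,7-bis(methoxymethoxy)-2,3-dihydro-4H-chromen-4-one | COc1cc([C@@H]2CC(=O)c3c(cc(OCOC)c(C/C=C(\C)CCC=C(C)C)c3OCOC)O2)cc(OC)c1OCOC | intermediate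
11 | (2S)-6-[(2E)-3,7-dimethylocta-2,6-dien-1-yl]-5,7-dihydroxy-2-(4-hydroxy-3,5-dimethoxyphenyl)-2,3-dihydro-4H-chromen-4-one | COc1cc([C@@H]2CC(=O)c3c(cc(O)c(C/C=C(\C)CCC=C(C)C)c3O)O2)cc(OC)c1O | target

**Step count and risks**

Total steps: 7. Longest linear sequence: 6 steps (1, 2, 3, 5, 6, 7).

Steps most likely to fail:

Step 6. Zinc insertion into the electron-rich, doubly ortho-substituted C–I bond may be slow, so that protonolysis of the arylzinc to the deiodinated flavanone competes, or the arylzinc may transfer sluggishly to the allylpalladium complex. The fallback sets out from 7 and keeps a neutral medium with geranyl bromide as the electrophile, but changes the aryl nucleophile to tin. Pd-catalysed stannylation of 7 with hexamethylditin (Pd(PPh3)4, toluene, 100 °C) should give (2S)-2-[3,5-dimethoxy-4-(methoxymethoxy)phenyl]-5,7-bis(methoxymethoxy)-6-(trimethylstannyl)-2,3-dihydro-4H-chromen-4-one F1. Stille coupling of F1 with 8 (Pd2(dba)3, AsPh3, DMF, 50 °C) should then return to the route at 10.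

Step 5. The electron-rich, peri-substituted chromone may add the aryl group slowly, facial discrimination may be insufficient, or hydroxide may open ring C of the product and erode the configuration at C2. The fallback sets out from 4 and 6 and replaces asymmetric catalysis by resolution. Conjugate arylation with the more active achiral catalyst [Rh(OH)(cod)]2 (dioxane/H2O, 50 °C) should give racemic 2-[3,5-dimethoxy-4-(methoxymethoxy)phenyl]-6-iodo-5,7-bis(methoxymethoxy)-2,3-dihydro-4H-chromen-4-one F2. Preparative chromatography on a polysaccharide chiral stationary phase should then separate it into 7, where the route is rejoined, and the (2R)-enantiomer F3, which is set aside.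

Step 2. Iodination may lose site selectivity, with attack at C8 (para to the free phenol) or double iodination. The fallback sets out from 2 and uses a delivery mechanism that can only reach the position ortho to the free 5-OH. Amine-mediated ortho-bromination (NBS, cat. iPr2NH, CH2Cl2, 0 °C), in which an N-bromoamine hydrogen-bonded to the phenol transfers bromine, should give 6-bromo-5-hydroxy-7-(methoxymethoxy)-4H-chromen-4-one F4. Etherification (NaH, MOMCl, DMF) should give 6-bromo-5,7-bis(methoxymethoxy)-4H-chromen-4-one F5. An aromatic Finkelstein exchange (NaI, CuI, trans-N,N'-dimethylcyclohexane-1,2-diamine, dioxane, 110 °C) should then return to the route at 4.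

**Further compounds**

F1 | step 6 | (2S)-2-[3,5-dimethoxy-4-(methoxymethoxy)phenyl]-5,7-bis(methoxymethoxy)-6-(trimethylstannyl)-2,3-dihydro-4H-chromen-4-one | COc1cc([C@@H]2CC(=O)c3c(cc(OCOC)c([Sn](C)(C)C)c3OCOC)O2)cc(OC)c1OCOC
F2 | step 5 | racemic 2-[3,5-dimethoxy-4-(methoxymethoxy)phenyl]-6-iodo-5,7-bis(methoxymethoxy)-2,3-dihydro-4H-chromen-4-one | COc1cc(C2CC(=O)c3c(cc(OCOC)c(I)c3OCOC)O2)cc(OC)c1OCOC
F3 | step 5 | (2R)-2-[3,5-dimethoxy-4-(methoxymethoxy)phenyl]-6-iodo-5,7-bis(methoxymethoxy)-2,3-dihydro-4H-chromen-4-one | COc1cc([C@H]2CC(=O)c3c(cc(OCOC)c(I)c3OCOC)O2)cc(OC)c1OCOC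
F4 | step 2 | 6-bromo-5-hydroxy-7-(methoxymethoxy)-4H-chromen-4-one | COCOc1cc2occc(=O)c2c(O)c1Br
F5 | step 2 | 6-bromo-5,7-bis(methoxymethoxy)-4H-chromen-4-one | COCOc1cc2occc(=O)c2c(OCOC)c1Br
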